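Late in the two earlier runs, at 80.0 min, the Q charged minus the L read came to 225 mM in Monday's run and 198 mM in Sunday's, although Sunday's charge was larger. With a scatter of 2 percentage points on each reading, I read these two values as one.

| flask | Q | remark | time |
|---|---|---|---|
| Monday's | 0.75 M | run made earlier |  |
| Sunday's | 1.1 M | run made earlier |  |
| flask | 1.5 M |  | 80 min |

| run | time / min | L / % | X / % | Q / % |
|---|---|---|---|---|
| Monday's | 4.00 | 48 | 22 | 24 |
| Monday's | 12.0 | 61 | 20 | 5 |
| Monday's | 25.0 | 64 | 22 | 6 |
| Monday's | 30.0 | 66 | 17 | 4 |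
| Monday's | 50.0 | 70 | 12 | 3 |
| Monday's | 60.0 | 74 | 17 | 5 |
| Monday's | 80.0 | 70 | 17 | 6 |
| Sunday's | 6.00 | 62 | 25 | 10 |
| Sunday's | 10.0 | 62 | 28 | 8 |
| Sunday's | 15.0 | 67 | 24 | 6 |
| Sunday's | 25.0 | 72 | 17 | 4 |
| Sunday's | 30.0 | 74 | 18 | 5 |
| Sunday's | 50.0 | 76 | 16 | 4 |
| Sunday's | 80.0 | 82 | 9 | 4 |

(scatter of a reading: 2 percentage points)

* ratio of L to X at 6.0 s
* ratio of L to X at 3.0 min
* ratio of L to X at 80 min

- a reading or a percentage of L counts all its forms, free or not

I laid out the time scales from the fastest up. Monday's Q of 24 % at 4.00 min gives a time constant of 2.80 min from the start. Sunday's X fell from 28 % at 10.0 min to 9 % at 80.0 min, a time constant of 61.7 min, much slower than the loss of Q. This looked like kinetic against thermodynamic control. In the new flask up to 3.0 min the drain of X has had little time, so I expected the split of the first readings, 2.18 on Monday's run and 2.48 on Sunday's, and took their mean, 2.33, for both 6.0 s and 3.0 min.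

Sunday's X was still falling between 50.0 min and 80.0 min, so I compared runs at the same clock time. I called the mean of the two values above the late stock, 211 mM: the concentration of whatever is not L at 80 min. I assumed it holds at the new charge too. X within that stock averaged 113 mM over the two runs, and I took that for the new flask as well. For the new flask, counting the whole charge as L gave a first ratio of 13.2; going round again with the stock taken off the charge gave 11.4.

The forecast was lower than my figure at 80 min: 2.1 at 6.0 s, 2.3 at 3.0 min and 8.5 at 80 min, with a range of 6 to 13 for the last, on the ground that “Higher concentration therefore favours L”.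

The flask gave 2.61 at 6.0 s, 2.28 at 3.0 min and 10.0 at 80 min.

    Q ⇌ L (K = 1.00, k = 0.00560 s⁻¹)
    Q ⇌ X (K = 2.90, k = 0.00210 s⁻¹)
    L ⇌ E (K = 2.30, k = 0.00230 s⁻¹)
    G ⇌ L, rate k4*(cs4 - [L]) while solid is left; crystals form when [L] > cs4 (solubility = 31.0 mM, k = 0.0330 s⁻¹)

At 80.0 min the flask held L at 84.3 %, with crystals G of 82.2 % counted in it, beside X at 8.41 %. Its late stock was 235 mM, against my 211 mM. For the neighbour flask, charged with 0.90 M of Q, my late stock predicts L at 76.6 % and, with my X, a ratio of 6.10. That flask held L at 76.4 % and gave a ratio of 6.39.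

The data were generated by integration with constants of no real substance.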